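(The earlier runs and the new flask are calculated for an exercise; the scatter is artificial.)

The 4 questions on this flask come down to one thing: how long J stays at work. The orders are read from starting rates, and the share in the Monday's run depends on J's lifetime.

| setting | Sunday's | Saturday's | Wednesday's | Thursday's | Monday's |
|---|---|---|---|---|---|
| E | 0.600 M | 0.300 M | 0.600 M | 0.600 M | 0.120 M |
| Z | 1.50 M | 1.20 M | 1.50 M | 2.20 M | 0.300 M |
| J | 0.0120 M | 0.0120 M | 0.0120 M | 0.0120 M | 0.0120 M |
| G |  |  | 0.180 M |  |  |
| time |  |  |  |  | 12 min |

| run | time / min | [G] / M |
|---|---|---|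
| Sunday's run | 0.48 | 0.0353 |
| Sunday's run | 0.82 | 0.0618 |
| Sunday's run | 1.4 | 0.0994 |
| Sunday's run | 2.4 | 0.1469 |
| Sunday's run | 4.1 | 0.2195 |
| Sunday's run | 7.0 | 0.2963 |
| Sunday's run | 12 | 0.3789 |
| Saturday's run | 0.48 | 0.0204 |
| Saturday's run | 0.82 | 0.0296 |
| Saturday's run | 1.4 | 0.0484 |
| Saturday's run | 2.4 | 0.0741 |
| Saturday's run | 4.1 | 0.1066 |
| Saturday's run | 7.0 | 0.1465 |
| Saturday's run | 12 | 0.1862 |
| Wednesday's run | 0.48 | 0.2141 |
| Wednesday's run | 0.82 | 0.2423 |
| Wednesday's run | 1.4 | 0.2786 |
| Wednesday's run | 2.4 | 0.3277 |
| Wednesday's run | 4.1 | 0.3976 |
| Wednesday's run | 7.0 | 0.4770 |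
| Wednesday's run | 12 | 0.5548 |
| Thursday's run | 0.48 | 0.0470 |
| Thursday's run | 0.82 | 0.0739 |
| Thursday's run | 1.4 | 0.1212 |
| Thursday's run | 2.4 | 0.1814 |
| Thursday's run | 4.1 | 0.2556 |
| Thursday's run | 7.0 | 0.3388 |
| Thursday's run | 12 | 0.4258 |

(scatter of a reading: 0.002 M)

- apparent order in [E] of the starting rate, round the charge of the Sunday's run (the rate where two percent of its E have turned into G) (one fixed amount of G, the same in the runs compared)
- apparent order in [Z] of the starting rate, round the charge of the Sunday's run (the rate where two percent of its E have turned into G)
- the Saturday's run starts with 0.300 M less of E and of Z than the Sunday's run, and with no G. Compared where both hold the same amount of E, once fifteen percent of what the Saturday's run was charged with has turned into G, is the Saturday's run faster, slower or alike (within a tenth)?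
- G in the Monday's run at 12 min, as a share of the E charged

- Overall: E + Z -> G, with J as catalyst.
- Constant volume, constant temperature.
- "The second partner" is Z.
- An order is taken over about fifteen percent of the charge, up and down.

Progress is reckoned here as ln(E charged / E left), because parallel paths then simply add. An E molecule has two ways to G: directly with Z, or through J. The tail of the Thursday's run is taken as the direct path alone, which gives a constant of 0.0440 L mol⁻¹ min⁻¹.

The fastest rung is the turn of J. Early in the Sunday's run, progress through J runs at

a = 0.0666 min⁻¹

which is about half of the E molecule's total chance. One turnover therefore takes 0.300 min.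

The next rung is the fading of J. The Sunday's progress at 12 min is 0.998. Of this, the direct path takes 0.676, using Z as it stands a third of the way through, and J gives 0.323. Dividing by a gives

4.84 min

the working life of J: the minutes of full starting activity that J delivers. This is 16.1 turnovers, as the turn is much shorter than the life. G does not set this life: the Wednesday's run, net of its added G, holds 0.148 M at 2.4 min, alike to the Sunday's 0.1469 M. Z does go with it. The same reckoning for the Thursday's run gives a = 0.0636 min⁻¹ and a life of 3.32 min, shorter by a ratio of 0.686, while the ratio of the Z charges is 0.682.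

So the Saturday's run, at the composition it shares with the Sunday's run, has younger J. It passes that point before 1.4 min at about 0.0324 M min⁻¹, and the Sunday's run passes it after 7.0 min at 0.0165 M min⁻¹. This reckoning therefore calls the Saturday's run faster.

The slowest rung is the direct path, with a time of 15.2 min in the Sunday's run, longer than the working life.

The Monday's run is the Sunday's diluted 5.00 times with J kept. The value of a is taken as the Sunday's, as the Thursday's run reads near it. The life is scaled by Z and the fade is taken as exponential:

life in the Monday's run = 24.2 min
through J: 0.630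
direct: 0.142
share of E as G at 12 min: 53.8%

The forecast gives orders of 0.8 and 0.56, calls the Saturday's run faster, and gives 34% (26% to 43%), lower than this reckoning, on the ground that “the catalyst must be dying with time”.

The flask gives orders of 0.74 in E and 0.74 in Z, the Saturday's run faster, and 58.2% in the Monday's run, 4.4 percentage points above this reckoning.

    J + E → Rx + L (13.98 L mol⁻¹ min⁻¹)
    Rx + Z → G + J (4.506 L mol⁻¹ min⁻¹)
    J + Z → Xi + Z (0.3726 L mol⁻¹ min⁻¹)
    E + Z → G (0.04428 L mol⁻¹ min⁻¹)

In this scheme J goes to Xi in a step with Z as partner, with k3 of 0.373 L mol⁻¹ min⁻¹. Scaled to the Z of the Saturday's run, the working life is 6.06 min. The G made in the Saturday's run comes to half of the charge at 7.30 min, and that life gives 47.5% there.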